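**Plan**
- Retrosynthetic cuts, in order: the acetate and the C11–O aryl ether; C9–C11 together with the position of the C8=C12 alkene (enol triflate carbonylation, then deconjugation); C1–C10, which opens ring A; C2–C3; C8–C12; C4–C5. This leads back to the ring of (R)-carvone.
- Enabling feature: the fusion carbon C10 is the third of the contiguous quaternary carbons C4, C5 and C10. It is α to C9 in ring B and is joined through C1 and C2 to the oxygen-bearing C3 in ring A. With ketones at C9 and C3, ring A holds a 1,5-diketone whose C1–C10 bond is a Michael bond.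
- Forward order: ring B is the carvone ring. The C4–C3 unit is attached at C5 and lengthened by C2–C1 to a vinyl ketone. Ring A is closed by the C10 enolate, C9 and C8 of ring B are then elaborated, and the coumarin is attached last.
- Stereochemistry: the carvone isopropenyl group (on C7) sends C4 to the opposite face of C5 and is then excised. The short tether relays C5 to C10 (cis-fusion). C3 comes from a dissolving-metal reduction to the equatorial 3β-alcohol. C9 comes from α-face protonation of a photodienol.

Key step: step 10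

Remark on numbering: drimane numbering is used throughout (ring A = C1–C5 and C10; ring B = C5–C10; C11 on C9; C12 on C8). β is the face that carries the C5 and C10 methyl groups.
Remark on epimers: centres α to the C9 ketone (C8, and C10 before step 10) and carbinol carbons that are later re-oxidised are assumed to be carried as epimer mixtures. They are written without descriptor, and none of them survives into the target.

**Step 1**
Reactants: 1 (R)-carvone
Product: 2 (5R)-1,2-dimethyl-5-(prop-1-en-2-yl)cyclohex-2-en-1-ol (C1 epimers)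
Conditions: MeLi, Et2O, −78 → 0 °C
Reagents that add atoms: methyllithium, [Li]C
Why: 1,2-addition of the hard organolithium to the enone carbonyl brings in the future C5 methyl group, and the new carbinol centre is irrelevant because it becomes sp2 in step 2.

**Step 2**
Reactants: 2 (5R)-1,2-dimethyl-5-(prop-1-en-2-yl)cyclohex-2-en-1-ol
Product: 3 (5S)-2,3-dimethyl-5-(prop-1-en-2-yl)cyclohex-2-en-1-one
Conditions: [C5H5NH][CrO3Cl], 4 Å MS, CH2Cl2, rt
Reagents that add atoms: pyridinium chlorochromate, [O-][Cr](=O)(=O)Cl.c1cc[nH+]cc1 (its oxo oxygen becomes the carbonyl oxygen)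
Why: in this Babler–Dauben oxidative transposition the chromate ester of the tertiary allylic alcohol shifts by a [3,3] path and is oxidised, which places the carbonyl at the future C9 and leaves a tetrasubstituted C5=C10 alkene, while the isopropenyl-bearing centre is untouched (its descriptor changes only through priorities).

**Step 3**
Reactants: 3 (5S)-2,3-dimethyl-5-(prop-1-en-2-yl)cyclohex-2-en-1-one; 4 1-methoxy-2-methyl-1-(trimethylsilyloxy)propene
Product: 6 methyl 2-[(1S,5S)-1,2-dimethyl-3-oxo-5-(prop-1-en-2-yl)cyclohexyl]-2-methylpropanoate (C10 epimers), via trimethylsilyl enol ether 5 (not isolated)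
Conditions: 4 (2 equiv), HNTf2 (5 mol %, gives Me3SiNTf2 in situ), CH2Cl2, −78 → −40 °C; then 1 M HCl, THF, 0 °C
Reagents that add atoms: 1-methoxy-2-methyl-1-(trimethylsilyloxy)propene 4, COC(O[Si](C)(C)C)=C(C)C
Why: in this Mukaiyama–Michael addition the silylated enone is attacked at C5 by the fully substituted ketene acetal carbon (C4) along the axial trajectory anti to the pseudoequatorial isopropenyl group, which sets C5 with the arm trans and the methyl cis to isopropenyl, and silyl transfer to the C9 oxygen keeps the crowded C4–C5 bond from reverting.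

**Step 4**
Reactants: 6 methyl 2-[(1S,5S)-1,2-dimethyl-3-oxo-5-(prop-1-en-2-yl)cyclohexyl]-2-methylpropanoate
Product: 8 methyl 2-[(1S)-1,2-dimethyl-3-oxocyclohexyl]-2-methylpropanoate (C10 epimers), via α-methoxy hydroperoxide 7 (not isolated)
Conditions: O3, MeOH, −78 °C; then FeSO4·7H2O (1.2 equiv), PhSH (1.5 equiv), −78 °C → rt
Reagents that add atoms: none
Why: in this hydrodealkenylation ozone cleaves the only alkene in methanol to 7, divalent iron reduces the O–O bond, the alkoxyl radical loses methyl acetate by β-scission, and the secondary C7 radical takes a hydrogen atom from PhSH, so the relay group leaves without trace while ketone, ester and C5 stay untouched.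

**Step 5**
Reactants: 8 methyl 2-[(1S)-1,2-dimethyl-3-oxocyclohexyl]-2-methylpropanoate
Product: 10 methyl 2-methyl-2-[(1S)-1,2,4-trimethyl-3-oxocyclohexyl]propanoate (C8 and C10 epimers), via lithium C8 enolate 9 (not isolated)
Conditions: LiN(i-Pr)2 (1.05 equiv), THF, −78 °C; MeI, −78 → 0 °C
Reagents that add atoms: iodomethane, CI
Why: in this kinetic enolate alkylation the hindered amide takes a proton from the C8 methylene rather than the tertiary C10–H beside quaternary C5, the ester has no α-hydrogen, and the early installation of C12 makes C9 the more shielded of the two later carbonyl positions, while the C8 configuration is irrelevant because C8 becomes sp2 in step 14.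

**Step 6**
Reactants: 10 methyl 2-methyl-2-[(1S)-1,2,4-trimethyl-3-oxocyclohexyl]propanoate
Product: 11 2-[(1S)-3-hydroxy-1,2,4-trimethylcyclohexyl]-2-methylpropan-1-ol (epimers at C8, C9, C10)
Conditions: LiAlH4, THF, 0 °C → reflux
Reagents that add atoms: none
Why: exhaustive hydride reduction is chosen because the neopentyl ester cannot be addressed beside the ketone, and both carbinol positions are re-oxidised in step 7, so the C9 configuration does not matter.

**Step 7**
Reactants: 11 2-[(1S)-3-hydroxy-1,2,4-trimethylcyclohexyl]-2-methylpropan-1-ol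
Product: 12 2-methyl-2-[(1S)-1,2,4-trimethyl-3-oxocyclohexyl]propanal (C8 and C10 epimers)
Conditions: (COCl)2, DMSO, CH2Cl2, −78 °C; Et3N, −78 → 0 °C
Reagents that add atoms: none
Why: in the Swern oxidation both hydroxyls are converted into alkoxysulfonium ions before base is added, so no hydroxy aldehyde can close to a six-membered lactol and be over-oxidised to a lactone.

**Step 8**
Reactants: 12 2-methyl-2-[(1S)-1,2,4-trimethyl-3-oxocyclohexyl]propanal; 13 vinylmagnesium bromide
Product: 14 (3S)-3-(3-hydroxy-2-methylpent-4-en-2-yl)-2,3,6-trimethylcyclohexan-1-one (epimers at C3, C8, C10)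
Conditions: CH2=CHMgBr (1.1 equiv), THF, −78 °C
Reagents that add atoms: vinylmagnesium bromide 13, C=C[Mg]Br
Why: Grignard 1,2-addition should pick the aldehyde over the C9 ketone, which lies between two methyl-bearing tertiary carbons, and the new C3 carbinol centre is erased in step 9.

**Step 9**
Reactants: 14 (3S)-3-(3-hydroxy-2-methylpent-4-en-2-yl)-2,3,6-trimethylcyclohexan-1-one
Product: 15 (3S)-2,3,6-trimethyl-3-(2-methyl-3-oxopent-4-en-2-yl)cyclohexan-1-one (C8 and C10 epimers)
Conditions: DMP (1,1,1-triacetoxy-1,2-benziodoxol-3-one), CH2Cl2, 0 °C → rt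
Reagents that add atoms: none
Why: Dess–Martin oxidation of the allylic alcohol under neutral conditions gives the vinyl ketone, which cannot enolise toward quaternary C4 and should therefore be isolable.

**Step 10**
Reactants: 15 (3S)-2,3,6-trimethyl-3-(2-methyl-3-oxopent-4-en-2-yl)cyclohexan-1-one
Product: 18 4,4,5β,8,10β-pentamethyl-cis-decalin-3,9-dione (C8 epimers), via potassium C10 enolate 16 (not isolated), via potassium C3 enolate 17 (not isolated)
Conditions: KOt-Bu (0.3 equiv), t-BuOH–THF (1:4), 0.01 M, −20 → 0 °C
Reagents that add atoms: none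
Why: tert-butoxide equilibrates the two tertiary α-positions of the C9 ketone, the C9=C10 enolate 16 bonds through C10 to the unsubstituted terminus C1 of the vinyl ketone, and t-BuOH protonates the resulting C3 enolate 17 at C2; the closest known reaction type is the intramolecular Michael addition of a ketone enolate to a tethered enone, an established entry to cis-decalindiones. Ring A closes in a 6-(enolexo)-endo-trig mode, because C1 and C2 both end up inside the new six-membered ring. The only new stereocentre, C10, is fixed by the tether: the chain C4–C3–C2–C1 hangs from the α-face of C5 and can reach only the α-lobe of the adjacent C10, so the C10 methyl is pushed β, cis to the C5 methyl, whereas a trans-fusion would require the chain to span both faces of ring B. In the productive half-chair the C4 arm is pseudoequatorial on ring B and the new bond forms axially, which leads straight to the chair–chair conformer with C4 equatorial and C1 axial on ring B and holds the C4–C5 bond near the nodal plane of the enolate, poorly aligned for retro-Michael loss of the arm. Site selectivity (C10, not C8) follows from ring size, since the C8 enolate could reach C1 only through a bridged eight-membered ring and its aldol onto C3 is reversible, and the arm has no enolisable hydrogen (C4 quaternary, C2 vinylic). High dilution, substoichiometric base and low temperature are meant to hold back oligomerisation of the enone and reversal of the closure.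

**Step 11**
Reactants: 18 4,4,5β,8,10β-pentamethyl-cis-decalin-3,9-dione
Product: 19 4,4,5β,8,10β-pentamethyl-cis-decalin-3β,9-diol (C8 and C9 epimers)
Conditions: Li, NH3(l), THF, EtOH, −78 → −33 °C
Reagents that add atoms: none
Why: dissolving-metal reduction of a ketone places oxygen equatorial and delivers only a proton to the crowded side, and in the preferred chair–chair form equatorial at C3 is β, whereas a hydride reagent would have to pass either the axial C6 methylene on the α-face or the axial 4β-methyl on the β-face; the C9 ketone is reduced too and is restored in step 13.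

**Step 12**
Reactants: 19 4,4,5β,8,10β-pentamethyl-cis-decalin-3β,9-diol
Product: 20 9-hydroxy-4,4,5β,8,10β-pentamethyl-cis-decalin-3β-yl pivalate (C8 and C9 epimers)
Conditions: t-BuCOCl (1.2 equiv), pyridine, DMAP (cat.), CH2Cl2, 40 °C
Reagents that add atoms: pivaloyl chloride, CC(C)(C)C(=O)Cl
Why: DMAP-catalysed acylation should distinguish the hydroxyls sterically, because the equatorial 3β-hydroxyl has the C2 methylene as one neighbour while the C9 hydroxyl sits between quaternary C10 and methyl-bearing C8, and the pivalate is non-enolisable (step 14), transparent at 254 nm (step 16) and removable in step 17.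

**Step 13**
Reactants: 20 9-hydroxy-4,4,5β,8,10β-pentamethyl-cis-decalin-3β-yl pivalate
Product: 21 4,4,5β,8,10β-pentamethyl-9-oxo-cis-decalin-3β-yl pivalate (C8 epimers)
Conditions: DMP, CH2Cl2, rt
Reagents that add atoms: none
Why: Dess–Martin oxidation copes with hindered secondary alcohols, gains from the strain released at C9, and returns the single ketone needed for ring B elaboration without touching the ester.

**Step 14**
Reactants: 21 4,4,5β,8,10β-pentamethyl-9-oxo-cis-decalin-3β-yl pivalate
Product: 23 4,4,5β,8,10β-pentamethyl-9-(trifluoromethylsulfonyloxy)-Δ8-octalin-3β-yl pivalate, via potassium C8 enolate 22 (not isolated)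
Conditions: KN(SiMe3)2 (1.3 equiv), THF, −78 → 0 °C; PhNTf2, 0 °C → rt
Reagents that add atoms: N-phenylbis(trifluoromethanesulfonimide), O=S(=O)(N(c1ccccc1)S(=O)(=O)C(F)(F)F)C(F)(F)F
Why: in this enol triflate formation C10 is quaternary, so only the C8=C9 enolate can form, and its O-sulfonylation follows the routine behaviour of 2,2,6-trisubstituted cyclohexanones and erases the C8 centre.

**Step 15**
Reactants: 23 4,4,5β,8,10β-pentamethyl-9-(trifluoromethylsulfonyloxy)-Δ8-octalin-3β-yl pivalate
Product: 24 methyl 4,4,5β,8,10β-pentamethyl-3β-pivaloyloxy-Δ8-octalin-9-carboxylate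
Conditions: Pd(OAc)2 (10 mol %), PPh3 (20 mol %), CO (1 atm), MeOH, Et3N, DMF, 60 °C
Reagents that add atoms: carbon monoxide, [C-]#[O+]; methanol, CO
Why: palladium-catalysed alkoxycarbonylation of a vinyl triflate (oxidative addition to zerovalent palladium formed in situ, CO insertion, methanolysis) makes the C9–C11 bond at the ester level, as known for triflates flanked by a quaternary carbon and a methyl-bearing alkene carbon.

**Step 16**
Reactants: 24 methyl 4,4,5β,8,10β-pentamethyl-3β-pivaloyloxy-Δ8-octalin-9-carboxylate
Product: 26 methyl 4,4,5β,10β-tetramethyl-8-methylene-3β-pivaloyloxy-cis-decalin-9β-carboxylate, via photodienol 25 (not isolated)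
Conditions: hν (254 nm, quartz), 1,2-dimethylimidazole (0.1 equiv), Et2O, −40 °C
Reagents that add atoms: none
Why: in this photodeconjugation of an α,β-unsaturated ester the excited carbonyl takes a hydrogen by a 1,5-shift from the only γ-position held cis to it by the ring, the C8 methyl, to give dienol 25, and base-mediated ketonisation should deliver the proton to C9 from the α-face because the β-face is covered by the axial C5 methyl in a 1,3-relationship, so C11 ends β and the transparent product accumulates.

**Step 17**
Reactants: 26 methyl 4,4,5β,10β-tetramethyl-8-methylene-3β-pivaloyloxy-cis-decalin-9β-carboxylate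
Product: 27 9β-(hydroxymethyl)-4,4,5β,10β-tetramethyl-8-methylene-cis-decalin-3β-ol
Conditions: LiAlH4, THF, 0 → 40 °C
Reagents that add atoms: none
Why: LiAlH4 reduces the C11 ester and cleaves the pivalate in one operation, and hydride addition to β,γ-unsaturated decalin esters is faster than deprotonation at C9, so the C9 configuration and the alkene position should hold.

**Step 18**
Reactants: 27 9β-(hydroxymethyl)-4,4,5β,10β-tetramethyl-8-methylene-cis-decalin-3β-ol; 28 umbelliferone
Product: 29 7-[(3β-hydroxy-4,4,5β,10β-tetramethyl-8-methylene-cis-decalin-9β-yl)methoxy]coumarin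
Conditions: 28 (1.2 equiv), PPh3, DIAD, THF, 0 °C → rt
Reagents that add atoms: umbelliferone 28, Oc1ccc2ccc(=O)oc2c1
Why: in the Mitsunobu etherification the acidic phenol displaces the activated primary C11 oxygen, whereas the secondary, neopentyl 3β-hydroxyl cannot undergo SN2 displacement and should be left free, and no stereocentre is involved.

**Step 19**
Reactants: 29 7-[(3β-hydroxy-4,4,5β,10β-tetramethyl-8-methylene-cis-decalin-9β-yl)methoxy]coumarin
Product: 30 target
Conditions: Ac2O, pyridine, DMAP (cat.), CH2Cl2, rt
Reagents that add atoms: acetic anhydride, CC(=O)OC(C)=O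
Why: DMAP-catalysed acetylation of an equatorial 3β-hydroxyl next to a gem-dimethyl carbon is routine and proceeds with retention under conditions harmless to the lactone and the exocyclic alkene.

**Compound list**
1 | (R)-carvone | O=C1C[C@H](C(C)=C)CC=C1C | starting material
2 | (5R)-1,2-dimethyl-5-(prop-1-en-2-yl)cyclohex-2-en-1-ol (C1 epimers) | CC1(O)C[C@H](C(C)=C)CC=C1C | intermediate
3 | (5S)-2,3-dimethyl-5-(prop-1-en-2-yl)cyclohex-2-en-1-one | O=C1C[C@@H](C(C)=C)CC(C)=C1C | intermediate
4 | 1-methoxy-2-methyl-1-(trimethylsilyloxy)propene | COC(O[Si](C)(C)C)=C(C)C | starting material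
5 | methyl 2-[(1S,5S)-1,2-dimethyl-5-(prop-1-en-2-yl)-3-(trimethylsilyloxy)cyclohex-2-en-1-yl]-2-methylpropanoate | C[Si](C)(C)OC1=C(C)[C@@](C)(C(C)(C)C(=O)OC)C[C@H](C(C)=C)C1 | intermediate
6 | methyl 2-[(1S,5S)-1,2-dimethyl-3-oxo-5-(prop-1-en-2-yl)cyclohexyl]-2-methylpropanoate (C10 epimers) | O=C1C[C@@H](C(C)=C)C[C@](C)(C(C)(C)C(=O)OC)C1C | intermediate
7 | methyl 2-[(1S,5S)-5-(1-hydroperoxy-1-methoxyethyl)-1,2-dimethyl-3-oxocyclohexyl]-2-methylpropanoate | O=C1C[C@@H](C(C)(OC)OO)C[C@](C)(C(C)(C)C(=O)OC)C1C | intermediate
8 | methyl 2-[(1S)-1,2-dimethyl-3-oxocyclohexyl]-2-methylpropanoate (C10 epimers) | O=C1CCC[C@](C)(C(C)(C)C(=O)OC)C1C | intermediate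
9 | lithium C8=C9 enolate of 8 | [Li+].[O-]C1=CCC[C@](C)(C(C)(C)C(=O)OC)C1C | intermediate
10 | methyl 2-methyl-2-[(1S)-1,2,4-trimethyl-3-oxocyclohexyl]propanoate (C8, C10 epimers) | O=C1C(C)CC[C@](C)(C(C)(C)C(=O)OC)C1C | intermediate
11 | 2-[(1S)-3-hydroxy-1,2,4-trimethylcyclohexyl]-2-methylpropan-1-ol (C8, C9, C10 epimers) | OC1C(C)CC[C@](C)(C(C)(C)CO)C1C | intermediate
12 | 2-methyl-2-[(1S)-1,2,4-trimethyl-3-oxocyclohexyl]propanal (C8, C10 epimers) | O=C1C(C)CC[C@](C)(C(C)(C)C=O)C1C | intermediate
13 | vinylmagnesium bromide | C=C[Mg]Br | starting material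
14 | (3S)-3-(3-hydroxy-2-methylpent-4-en-2-yl)-2,3,6-trimethylcyclohexan-1-one (C3, C8, C10 epimers) | O=C1C(C)CC[C@](C)(C(C)(C)C(O)C=C)C1C | intermediate
15 | (3S)-2,3,6-trimethyl-3-(2-methyl-3-oxopent-4-en-2-yl)cyclohexan-1-one (C8, C10 epimers) | O=C1C(C)CC[C@](C)(C(C)(C)C(=O)C=C)C1C | intermediate
16 | potassium C9=C10 enolate of 15 | [K+].[O-]C1=C(C)[C@@](C)(C(C)(C)C(=O)C=C)CCC1C | intermediate
17 | potassium C2=C3 enolate of 18 | [K+].O=C1C(C)CC[C@]2(C)C(C)(C)C([O-])=CC[C@]12C | intermediate
18 | 4,4,5β,8,10β-pentamethyl-cis-decalin-3,9-dione (C8 epimers) | O=C1C(C)CC[C@]2(C)C(C)(C)C(=O)CC[C@]12C | intermediate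
19 | 4,4,5β,8,10β-pentamethyl-cis-decalin-3β,9-diol (C8, C9 epimers) | OC1C(C)CC[C@]2(C)C(C)(C)[C@@H](O)CC[C@]12C | intermediate
20 | 9-hydroxy-4,4,5β,8,10β-pentamethyl-cis-decalin-3β-yl pivalate (C8, C9 epimers) | OC1C(C)CC[C@]2(C)C(C)(C)[C@@H](OC(=O)C(C)(C)C)CC[C@]12C | intermediate
21 | 4,4,5β,8,10β-pentamethyl-9-oxo-cis-decalin-3β-yl pivalate (C8 epimers) | O=C1C(C)CC[C@]2(C)C(C)(C)[C@@H](OC(=O)C(C)(C)C)CC[C@]12C | intermediate
22 | potassium C8=C9 enolate of 21 | [K+].[O-]C1=C(C)CC[C@]2(C)C(C)(C)[C@@H](OC(=O)C(C)(C)C)CC[C@]12C | intermediate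
23 | 4,4,5β,8,10β-pentamethyl-9-(trifluoromethylsulfonyloxy)-Δ8-octalin-3β-yl pivalate | O=S(=O)(OC1=C(C)CC[C@]2(C)C(C)(C)[C@@H](OC(=O)C(C)(C)C)CC[C@]12C)C(F)(F)F | intermediate
24 | methyl 4,4,5β,8,10β-pentamethyl-3β-pivaloyloxy-Δ8-octalin-9-carboxylate | COC(=O)C1=C(C)CC[C@]2(C)C(C)(C)[C@@H](OC(=O)C(C)(C)C)CC[C@]12C | intermediate
25 | photodienol (C9=C11 ketene hemiacetal, C8=C12 methylene) | COC(O)=C1C(=C)CC[C@]2(C)C(C)(C)[C@@H](OC(=O)C(C)(C)C)CC[C@]12C | intermediate
26 | methyl 4,4,5β,10β-tetramethyl-8-methylene-3β-pivaloyloxy-cis-decalin-9β-carboxylate | C=C1CC[C@]2(C)C(C)(C)[C@@H](OC(=O)C(C)(C)C)CC[C@]2(C)[C@H]1C(=O)OC | intermediate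
27 | 9β-(hydroxymethyl)-4,4,5β,10β-tetramethyl-8-methylene-cis-decalin-3β-ol | C=C1CC[C@]2(C)C(C)(C)[C@@H](O)CC[C@]2(C)[C@H]1CO | intermediate
28 | umbelliferone | Oc1ccc2ccc(=O)oc2c1 | starting material
29 | 7-[(3β-hydroxy-4,4,5β,10β-tetramethyl-8-methylene-cis-decalin-9β-yl)methoxy]coumarin | C=C1CC[C@]2(C)C(C)(C)[C@@H](O)CC[C@]2(C)[C@H]1COc1ccc2ccc(=O)oc2c1 | intermediate
30 | target | C=C1CC[C@]2(C)C(C)(C)[C@@H](OC(C)=O)CC[C@]2(C)[C@H]1COc1ccc2ccc(=O)oc2c1 | target

Total step count: 19. Longest linear sequence: 19 steps, from 1 to 30.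

**Steps most likely to fail**

**Step 3.** Bond formation between a fully substituted ketene acetal carbon and the fully substituted β-carbon of the enone may be too slow. Silyl scrambling, 1,2-addition or acid-induced isomerisation of the isopropenyl group could then take over.

The fallback makes the C4–C5 bond with a small nucleophile and builds the quaternary C4 afterwards by enolate alkylation. It sets out from 3.
- Commercial 1-(tert-butyldimethylsilyloxy)-1-methoxyethene is added under the same silyl Lewis acid catalysis, again anti to isopropenyl. This gives methyl 2-[(1R,5S)-3-(tert-butyldimethylsilyloxy)-1,2-dimethyl-5-(prop-1-en-2-yl)cyclohex-2-en-1-yl]acetate F1, which is kept as its enol ether so that C9 stays masked.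
- α-Methylation (LiN(i-Pr)2, THF, −78 °C; MeI) gives the monomethyl ester F2.
- A second methylation (LiN(i-Pr)2, DMPU; MeI) gives the gem-dimethyl ester F3.
- 1 M HCl in THF cleaves the enol ether, and the route is rejoined at 6.

**Step 10.** The same C10 enolate can fragment the strained C4–C5 bond by retro-Michael reaction. The vinyl ketone can oligomerise, and the closure itself can revert.

The fallback forms the same C1–C10 bond by irreversible enolate alkylation, with C3 held at the alcohol level so that neither retro-Michael path exists. It sets out from 14.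
- Silylation (t-BuMe2SiOTf, 2,6-lutidine) gives the silyl ether F4.
- Hydroboration of the vinyl group with 9-BBN and NaBO3 work-up gives the primary alcohol F5.
- An Appel reaction (I2, PPh3, imidazole) gives the primary iodide F6.
- KOt-Bu in THF closes ring A (6-exo-tet, the same α-face constraint from the tether) to the 3-silyloxy-cis-decalin-9-one F7.
- Bu4NF gives the 3-hydroxy ketone F8.
- Dess–Martin oxidation comes back to the route at 18.

**Step 16.** Facial selectivity in the ketonisation of the dienol may be poor. Conversion may also be slow because the crowded enoate is twisted out of conjugation.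

The fallback replaces the photochemical hydrogen shift by a ground-state anionic deconjugation with an external, bulky proton donor. It sets out from 24.
- Kinetic γ-deprotonation with LiN(i-Pr)2 and DMPU in THF at −78 °C takes a proton from the C8 methyl, which lies syn to the ester. This gives the lithium dienolate F9.
- A quench at −78 °C with 2,6-di-tert-butyl-4-methylphenol, which can approach C9 only from the open α-face, returns to the route at 26.

**Further compounds**
F1 | step 3 | methyl 2-[(1R,5S)-3-(tert-butyldimethylsilyloxy)-1,2-dimethyl-5-(prop-1-en-2-yl)cyclohex-2-en-1-yl]acetate | CC(C)(C)[Si](C)(C)OC1=C(C)[C@@](C)(CC(=O)OC)C[C@H](C(C)=C)C1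
F2 | step 3 | methyl 2-[(1R,5S)-3-(tert-butyldimethylsilyloxy)-1,2-dimethyl-5-(prop-1-en-2-yl)cyclohex-2-en-1-yl]propanoate (C4 epimers) | CC(C)(C)[Si](C)(C)OC1=C(C)[C@@](C)(C(C)C(=O)OC)C[C@H](C(C)=C)C1
F3 | step 3 | methyl 2-[(1S,5S)-3-(tert-butyldimethylsilyloxy)-1,2-dimethyl-5-(prop-1-en-2-yl)cyclohex-2-en-1-yl]-2-methylpropanoate | CC(C)(C)[Si](C)(C)OC1=C(C)[C@@](C)(C(C)(C)C(=O)OC)C[C@H](C(C)=C)C1
F4 | step 10 | (3S)-3-[3-(tert-butyldimethylsilyloxy)-2-methylpent-4-en-2-yl]-2,3,6-trimethylcyclohexan-1-one (C3, C8, C10 epimers) | O=C1C(C)CC[C@](C)(C(C)(C)C(O[Si](C)(C)C(C)(C)C)C=C)C1C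
F5 | step 10 | (3S)-3-[3-(tert-butyldimethylsilyloxy)-5-hydroxy-2-methylpentan-2-yl]-2,3,6-trimethylcyclohexan-1-one | O=C1C(C)CC[C@](C)(C(C)(C)C(O[Si](C)(C)C(C)(C)C)CCO)C1C
F6 | step 10 | (3S)-3-[3-(tert-butyldimethylsilyloxy)-5-iodo-2-methylpentan-2-yl]-2,3,6-trimethylcyclohexan-1-one | O=C1C(C)CC[C@](C)(C(C)(C)C(O[Si](C)(C)C(C)(C)C)CCI)C1C
F7 | step 10 | 3-(tert-butyldimethylsilyloxy)-4,4,5β,8,10β-pentamethyl-cis-decalin-9-one (C3, C8 epimers) | O=C1C(C)CC[C@]2(C)C(C)(C)C(O[Si](C)(C)C(C)(C)C)CC[C@]12C
F8 | step 10 | 3-hydroxy-4,4,5β,8,10β-pentamethyl-cis-decalin-9-one (C3, C8 epimers) | O=C1C(C)CC[C@]2(C)C(C)(C)C(O)CC[C@]12C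
F9 | step 16 | lithium dienolate of 24 (C9=C11, C8=C12) | [Li+].COC([O-])=C1C(=C)CC[C@]2(C)C(C)(C)[C@@H](OC(=O)C(C)(C)C)CC[C@]12C
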